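**Leftover.** At 12.0 h the dusk run leaves 31.0% of the solid substrate charged outside its three readings. At 12.0 h the summer run leaves 6.00%. In the dusk run, c(reagent) stands below c(solid substrate), so reagent is the limiting reagent by charge there.

common to all: solid substrate 0.050 M; catalyst 50 µM

| flask | reagent | remark | time |
|---|---|---|---|
| dusk | 0.040 M | run made earlier |  |
| summer | 0.090 M | run made earlier |  |
| flask | 0.0600 M |  | 10 h |

| run | time / h | isomer of the product / % | target / % | solid substrate / % |
|---|---|---|---|---|
| dusk | 0.250 | 12 | 10 | 52 |
| dusk | 0.667 | 14 | 26 | 29 |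
| dusk | 1.50 | 14 | 42 | 12 |
| dusk | 4.00 | 8 | 55 | 3 |
| dusk | 12.0 | 7 | 58 | 4 |
| summer | 0.250 | 13 | 33 | 37 |
| summer | 0.667 | 24 | 63 | 0 |
| summer | 1.50 | 16 | 72 | 0 |
| summer | 4.00 | 8 | 82 | 0 |
| summer | 12.0 | 7 | 87 | 0 |

(each reading ± 2 percentage points)

- at the start none of the solid substrate is in solution
- a reading or a percentage of target counts all its forms, free or not

1. when, up to 10 h, the flask holds most isomer of the product
2. the amount of isomer of the product, in percent of the solid substrate charged, at that time

**Reagent.** The two runs differ in their reagent charge, 0.800 against 1.80 equivalents. Their peak isomer readings are 14% and 24%, each with a scatter of 2 percentage points. The rise is 10 points per equivalent of reagent. This rise is the peak gain. The flask holds 1.20 equivalents, so the peak gain, reckoned up from the dusk run, gives 18.0%.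

**Time, catalyst.** In both runs the peak reading stands by 1.50 h, earlier than 10 h. The time limit should therefore leave the flask's peak in place, between 0.667 h and 1.50 h. The catalyst charge is the same in both runs and the flask, so the readings give no slope for it.

**Forecast.** The forecast, 19% at 0.8 h, stands above the 18.0% reckoned here: “Interpolating between 14 and 24 gives about 19%, at about 0.8 h”.

**Result.** The flask holds most isomer at 0.902 h, with 20.9%.

    starting material + reagent ⇌ target (K = 12.0 L mol⁻¹, k = 0.0250 L mol⁻¹ s⁻¹)
    starting material + reagent ⇌ isomer of the product (K = 43.0 L mol⁻¹, k = 0.0110 L mol⁻¹ s⁻¹)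
    target + catalyst ⇌ isomer of the product + catalyst, rate k3*[catalyst]*[target] forward; the back reaction follows from the equilibrium constant (k = 8.70 L mol⁻¹ s⁻¹)
    2 starting material → homo dimer (k = 5.10 × 10⁻⁶ L mol⁻¹ s⁻¹)
    crystals ⇌ target, rate k5*(cs5 - [target]) while solid is left; crystals form when [target] > cs5 (solubility = 1.20 mM, k = 0.0140 s⁻¹)
    solid substrate ⇌ starting material, rate k6*(cs6 - [starting material]) while solid is left; crystals form when [starting material] > cs6 (solubility = 15.0 mM, k = 0.00690 s⁻¹)

**Weak charge.** The flask's peak lies 2.9 points above the peak-gain figure. Changed one at a time from the dusk run, reagent moves the peak from 15.3% to 20.9%, while time leaves it at 15.3%. A neighbouring flask holds 0.015 M of reagent, or 0.300 equivalents. For it the peak gain gives 9.00%, and that neighbouring flask reaches 8.69%.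

Readings and results are simulated with constants of no real substance; scatter was added.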